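The J left over in a flask is its charge minus what has dissolved, so one quantity carries the reckoning: the dissolving budget B, the J taken into solution per starting volume by the asked time.

- maple: J 0.12 M; D 0.75 M (fed, over 15 h); run made earlier; the fed solution adds 0.25 times the starting volume
- flask: J 0.25 M; D 0.750 M (fed, over 15 h); time 15 h; the fed solution adds 0.25 times the starting volume

- maple (time / h: E / %, Z / %): 0.500: 0.6, 9.8; 1.00: 0, 19.8; 1.50: 0.3, 27.1; 2.00: 0.7, 33.6; 2.50: 2.2, 38.8; 3.00: 0.2, 43.6

(readings scatter by 0.5 percentage points)

- concentration of E (only what is free in solution) at 15 h, in M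
- concentration of Z at 15 h, in M
- concentration of J at 15 h (only what is still solid), in M
- concentration of Q at 15 h, in M

- percentages count the J that a species holds: one Q counts as two
- E is meant together with its X
- every charge counts on the volume at the start, and the solution that is fed holds the whole dose
- solid, in amounts per volume of the solution: J, X
- steps that have been proposed: J <-> Z; Z + D <-> E; 2 Z -> Q; X <-> E
- at the start none of J is in solution
- the concentration of E that is asked is that of its free form alone
- Z means what is dissolved; the solid is not counted in it

The maple readings give a first dissolving rate r and, from the shrinking gains of Z over two spans of 1.50 h, a read ceiling c of dissolved Z: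

r = 0.0238 M h⁻¹, c = 0.0831 M

This reckoning assumes that the rate is r(1 − [Z]/c) while solid lies there, which is zero-order in the solid.

Two extremes bound the flask. If Z were removed at once, the rate would stay r and the solid would go at 10.5 h, since 0.357 M is more than the charge. If Z were never removed, [Z] would stop at c, and B, counted per starting volume, would reach c(1 + 0.25) = 0.104 M by 15 h.

The rate is linear in [Z], so replacing the curve by its mean costs nothing; the error lies in the guessed mean. Taking that mean as c/2:

B = (r/2)·15 h = 0.178 M

This is less than the charge, and solid survives while mean [Z] exceeds 0.0248 M. In the diluted flask, solid J comes to 0.0574 M.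

The forecast gives E 0.045 M, Z 0.11 M, J 0.05 M and Q 0.015 M: “The J+Z pool falls to about 0.17 M, split about 0.11 Z and 0.05 J”. Its J stands below this reckoning's.

The flask gives E 0.0175 M, Z 0.0708 M, J 0.0657 M and Q 0.0209 M.

    J ⇌ Z, rate k1*(cs1 - [Z]) while solid is left; crystals form when [Z] > cs1 (solubility = 0.100 M, k = 0.256 h⁻¹)
    Z + D ⇌ E (K = 23.0 L mol⁻¹, k = 0.0732 L mol⁻¹ h⁻¹)
    2 Z → Q (k = 0.385 L mol⁻¹ h⁻¹)
    X ⇌ E, rate k4*(cs4 - [E]) while solid is left; crystals form when [E] > cs4 (solubility = 17.0 mM, k = 4.94 h⁻¹)

Half of the dissolving up to 15 h was done by 5.51 h, so the rate did not stay at its mean. The J taken up in the flask is 0.168 M per starting volume, against B of 0.178 M.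

In the neighbour flask with 0.62 M of J, the same B leaves 0.354 M of solid J. That neighbour flask gives 0.362 M, with Z at 0.0708 M, as in the flask.

The earlier runs and the new flask are calculated with constants of no real substance.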